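**Retrosynthetic overview**

- The cis-2,5-oxolane target comes from face-selective hydrogenation of an exocyclic 2-alkylidene oxolane (a vinylogous ester); C2 is set last, relative to C5.
- The vinylogous ester comes from Claisen acylation of the methyl-side enolate of hexadecan-2-one by (R)-γ-octalactone, followed by cyclodehydration.
- (R)-γ-Octalactone comes from a catalytic asymmetric homoaldol: a β-metallated propanoate (ester homoenolate from a silyloxycyclopropane) adds to pentanal. This makes ring bond C4–C5 (the dissonant 1,4-dioxygen pattern) and sets C5.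
- Ring order: the γ-lactone ring forms in step 1, is opened and re-closed as the 2-alkylidene oxolane in step 2, and is saturated in step 3. No protecting groups are used.

Assumption: the SMILES is read as the cis isomer, 1-[(2R,5R)-5-butyloxolan-2-yl]hexadecan-2-one; compounds 1, 2 and 6 and the named catalysts are taken as catalogue items.

**Step 1**
Reactants: 1 pentanal; 2 [(1-ethoxycyclopropyl)oxy]trimethylsilane
Product: 5 (5R)-5-butyloxolan-2-one, via bis(3-ethoxy-3-oxopropyl)zinc 3 (not isolated), via ethyl (4R)-4-hydroxyoctanoate 4 (not isolated)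
Conditions: 2 (3.2 equiv), ZnCl2 (1.6 equiv), Et2O, rt, then Me3SiCl/Et2O stripped in vacuo; Ti(OiPr)4 (2 equiv), (1R,2R)-1,2-bis(trifluoromethanesulfonamido)cyclohexane (10 mol%), PhMe, −20 °C, then 1 (1 equiv), 16 h; 1 M HCl; TsOH (cat.), PhMe, rt
Reagents that add atoms: none
Why: Proposed new method: asymmetric homoaldol (ester homoenolate + aldehyde) in which the internally chelated zinc homoenolate 3 is inert to aldehydes once Me3SiCl is removed, so C–C bond formation runs only through Zn→Ti transfer of the CH2CH2CO2Et group to the chiral bis(sulfonamido)titanium complex, which delivers it to the Si face of Ti-bound pentanal and sets the carbinol centre as R (the (1R,2R)-ligand is chosen by analogy with its Si-face alkyl transfers, and the (1S,2S)-ligand is used if the sense proves opposite); the closest known reactions are the Ti–bis(sulfonamide)-catalysed additions of ester-functionalised dialkylzincs to aliphatic aldehydes and the racemic Me3SiCl- or TiCl4-promoted homoaldol of the same cyclopropane reagent, and acid then lactonises 4 to 5.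

**Step 2**
Reactants: 5 (5R)-5-butyloxolan-2-one; 6 hexadecan-2-one
Product: 9 (1E)-1-[(5R)-5-butyloxolan-2-ylidene]hexadecan-2-one, via lithium hexadec-1-en-2-olate 7 (not isolated), via (5R)-5-hydroxytetracosane-8,10-dione 8 (not isolated)
Conditions: 6 (2.2 equiv), LDA (2.2 equiv), THF, −78 °C; 5 (1 equiv), −78 → 0 °C; 1 M HCl; crude 8, anhydrous (CO2H)2, CH2Cl2, rt
Reagents that add atoms: none
Why: Crossed Claisen condensation in which the kinetic methyl-side enolate 7 acylates on the lactone carbonyl and the ring-opened β-diketone is deprotonated by the second equivalent of 7 (driving the equilibrium and returning 6), after which acid closes the γ-hydroxy ketone to its hemiketal and dehydrates it to the conjugated exocyclic enol ether (E favoured, any Z isomer converges in step 3); C5 is never part of a breaking bond and stays R.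

**Step 3**
Reactants: 9 (1E)-1-[(5R)-5-butyloxolan-2-ylidene]hexadecan-2-one
Product: 10 1-[(2R,5R)-5-butyloxolan-2-yl]hexadecan-2-one
Conditions: H2 (3 atm), 5% Rh/Al2O3, EtOAc, rt
Reagents that add atoms: none
Why: Substrate-controlled heterogeneous hydrogenation of a 5-substituted 2-alkylidene oxolane, in which the alkene adsorbs on rhodium through the ring face anti to the C5 butyl group, so the new C2–H is trans to butyl and the 2-oxohexadecyl chain is cis to it (2R; about 9:1 or better is expected by analogy with nonactate-type precursors), while Rh/Al2O3 in a non-alcohol solvent spares the dialkyl ketone and the enol-ether C–O bond.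

**Compound list**

1 | pentanal | CCCCC=O | starting material
2 | [(1-ethoxycyclopropyl)oxy]trimethylsilane | CCOC1(CC1)O[Si](C)(C)C | starting material
3 | bis(3-ethoxy-3-oxopropyl)zinc | CCOC(=O)CC[Zn]CCC(=O)OCC | intermediate
4 | ethyl (4R)-4-hydroxyoctanoate | CCCC[C@@H](O)CCC(=O)OCC | intermediate
5 | (5R)-5-butyloxolan-2-one | CCCC[C@@H]1CCC(=O)O1 | intermediate
6 | hexadecan-2-one | CC(=O)CCCCCCCCCCCCCC | starting material
7 | lithium hexadec-1-en-2-olate | [Li+].[O-]C(=C)CCCCCCCCCCCCCC | intermediate
8 | (5R)-5-hydroxytetracosane-8,10-dione | CCCC[C@@H](O)CCC(=O)CC(=O)CCCCCCCCCCCCCC | intermediate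
9 | (1E)-1-[(5R)-5-butyloxolan-2-ylidene]hexadecan-2-one | O=C(CCCCCCCCCCCCCC)/C=C1/O[C@H](CCCC)CC1 | intermediate
10 | 1-[(2R,5R)-5-butyloxolan-2-yl]hexadecan-2-one | CCCCCCCCCCCCCCC(=O)C[C@H]1CC[C@@H](CCCC)O1 | target

**Totals**

Total steps: 3. Longest linear sequence: 3 (1 → 5 → 9 → 10; 2 and 6 enter as purchased partners).

**Steps most likely to fail, with fallbacks**

Step 1 is the riskiest: the β-ester chelate may make alkyl transfer to titanium slow or poorly enantioselective. The fallback sets out from 1 and comes back at 4. A thiazolium-catalysed Stetter reaction of 1 with ethyl acrylate (3-benzyl-5-(2-hydroxyethyl)-4-methylthiazolium chloride 10 mol%, Et3N, EtOH, 80 °C) gives ethyl 4-oxooctanoate F1. Here the Breslow intermediate of pentanal acts as the acyl anion and attacks the acrylate β-carbon, so the same C–C bond is made. Asymmetric hydrogenation of F1 with RuCl2[(R)-BINAP] (H2 100 atm, EtOH, 35 °C; ligand sense by analogy with β-keto esters, (S)-BINAP if it proves reversed) gives 4, which is lactonised to 5 with TsOH as in step 1. This costs one extra step.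

Step 2 may fail through sluggish acylation of a ketone enolate by the lactone, or through enolate equilibration and self-aldol on warming. The fallback sets out from 5 and comes back at 9. Lactone 5 is opened with MeNH(OMe)·HCl/i-PrMgCl (THF, −20 °C) to (4R)-4-hydroxy-N-methoxy-N-methyloctanamide F2. This is silylated (TESCl, imidazole, CH2Cl2) to (4R)-N-methoxy-N-methyl-4-[(triethylsilyl)oxy]octanamide F3. Enolate 7 (1.3 equiv, THF, −78 → 0 °C) is acylated by F3 through the stable chelated tetrahedral adduct to give (5R)-5-[(triethylsilyl)oxy]tetracosane-8,10-dione F4. TsOH·H2O in wet CH2Cl2 then removes the silyl group and cyclodehydrates to 9.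

Step 3 may give an insufficient cis:trans ratio, or suffer C=O reduction or C–O hydrogenolysis on the metal surface. The fallback sets out from 9 and comes back at 10. Homogeneous Rh(I)-catalysed 1,4-hydrosilylation (Et3SiH, (Ph3P)3RhCl 1 mol%, PhMe, 50 °C) delivers hydride to ring C2, again anti to butyl, and traps the enolate as triethyl({(1Z)-1-[(2R,5R)-5-butyloxolan-2-yl]hexadec-1-en-2-yl}oxy)silane F5, leaving the carbonyl oxidation level and the ring C–O bonds untouched. Buffered hydrolysis (AcOH/THF/H2O, rt; no base, to avoid retro-oxa-Michael scrambling) gives 10. This fallback fixes chemoselectivity; it is not expected to improve the cis:trans ratio by itself, but a chiral bisphosphine on the soluble catalyst could add catalyst control to the substrate bias.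

**Further compounds**

F1 | step 1 | ethyl 4-oxooctanoate | CCCCC(=O)CCC(=O)OCC
F2 | step 2 | (4R)-4-hydroxy-N-methoxy-N-methyloctanamide | CCCC[C@@H](O)CCC(=O)N(C)OC
F3 | step 2 | (4R)-N-methoxy-N-methyl-4-[(triethylsilyl)oxy]octanamide | CCCC[C@@H](O[Si](CC)(CC)CC)CCC(=O)N(C)OC
F4 | step 2 | (5R)-5-[(triethylsilyl)oxy]tetracosane-8,10-dione | CCCC[C@@H](O[Si](CC)(CC)CC)CCC(=O)CC(=O)CCCCCCCCCCCCCC
F5 | step 3 | triethyl({(1Z)-1-[(2R,5R)-5-butyloxolan-2-yl]hexadec-1-en-2-yl}oxy)silane | CCCCCCCCCCCCCC/C(O[Si](CC)(CC)CC)=C/[C@H]1CC[C@@H](CCCC)O1
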